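The earlier runs and the new flask stem from a simulated flask for an exercise; scatter was added.

Slowness is the first thing to read here. In the noon run, the substrate's local time constant, the time it takes to fall by a factor of e, reads 22.7 s between 10.0 s and 15.0 s. Between 50.0 s and 90.0 s it reads 129 s, far longer, so you aren't looking at a first-order decay with one lifetime. But that run has one enzyme charge, and the questions are about changing it.

in all of them: substrate 0.10 M

| run | enzyme | remark |
|---|---|---|
| noon | 0.075 mol% | run made earlier |
| flask | 0.05 mol% |  |

- noon (time / s: target / %, substrate / %): 10.0: 43.5, 57.2; 15.0: 52.1, 45.9; 25.0: 62.7, 36.6; 50.0: 72.1, 25.9; 90.0: 79.9, 19.0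

(each reading ± 1 percentage point)

1. factor on the rate of making target when 20% of the substrate are converted if enzyme is charged twice over
2. factor on the rate when 20% of the substrate are converted if enzyme is charged at 0.01 mol% instead

Compare flasks at the same conversion and the same substrate charge of 0.10 M: substrate and target then stand at the same levels, so in my reckoning what differs is the working enzyme. My own reckoning uses two extremes you can solve in your head. If every enzyme works, the rate follows the charge factor, the new charge over the old, which is 0.200 for the lower charge and 2.00 for the doubled one. If enzyme idles in pairs so heavily that the free part goes as the square root of the charge, the factors become 0.447 and 1.41. Partial pairing lies between, so I commit to those two ranges. This is a guess: no earlier run changes the charge of enzyme.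

The forecast gives 2 and 0.2: “The rate at fixed conversion is then simply proportional to enzyme”.

The flask gives 1.53, less than the forecast's 2, and 0.325, more than its 0.2; both lie between my two extremes. Its scheme is:

    substrate + enzyme → target + enzyme, rate k1*[substrate]^3*[enzyme]/(1 + ([substrate]/Kh1)^3) (0.100 M, k = 5.50 × 10⁵ L³ mol⁻³ s⁻¹)
    2 enzyme ⇌ resting dimer, settled at all times (K = 31000 L mol⁻¹)

At 20% conversion in this flask, 42.9% of the catalyst is enzyme and 57.1% is resting dimer, the resting state, while with 0.01 mol% charged the shares are 69.8% and 30.2%. The working share is thus larger at the lower charge, and the charge factor 0.200 times the ratio of those working shares comes to 0.325.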